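All runs come from a simulation with made-up constants; scatter was added.

4 questions stood on the board, and I brought one quantity to them.

| flask | starting material | reagent | remark | time |
|---|---|---|---|---|
| Sunday's | 0.094 M | 0.122 M | run made earlier |  |
| Thursday's | 0.094 M | 0.17 M | run made earlier |  |
| Friday's | 0.094 M | 0.27 M | run made earlier |  |
| Monday's | 0.047 M | 0.122 M | run made earlier |  |
| south | 0.094 M | 0.122 M (fed, over 5.0 d) | all else is in the flask from the start; the feed brings no volume worth counting | 6.0 d |
| north-east | 0.094 M | 0.122 M | everything together at the start | 6.0 d |
| north-west | 0.094 M (fed, over 5.0 d) | 0.122 M | all else is in the flask from the start; the feed brings no volume worth counting | 6.0 d |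

| run | time / d | triple product / % | side product / % |
|---|---|---|---|
| Sunday's | 0.250 | 2 | 0 |
| Sunday's | 0.500 | 0 | 0 |
| Sunday's | 1.04 | 1 | 2 |
| Sunday's | 2.08 | 0 | 0 |
| Sunday's | 4.00 | 6 | 3 |
| Thursday's | 0.625 | 2 | 3 |
| Thursday's | 1.04 | 0 | 1 |
| Thursday's | 2.08 | 4 | 0 |
| Thursday's | 4.00 | 7 | 7 |
| Thursday's | 8.00 | 16 | 16 |
| Friday's | 0.625 | 0 | 0 |
| Friday's | 1.04 | 4 | 0 |
| Friday's | 2.08 | 14 | 4 |
| Friday's | 4.00 | 28 | 6 |
| Friday's | 8.00 | 43 | 17 |
| Monday's | 0.625 | 1 | 2 |
| Monday's | 1.04 | 1 | 0 |
| Monday's | 2.08 | 5 | 1 |
| Monday's | 4.00 | 13 | 5 |
| Monday's | 8.00 | 19 | 15 |

(each reading ± 1.5 percentage points)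
* the flask with the highest share of triple product in triple product plus side product ("all alike" if they lie within 1.5 percentage points) (south / north-east / north-west / all alike)
* share of triple product in triple product plus side product at the end, south
* share of triple product in triple product plus side product at the end, north-east
* share of triple product in triple product plus side product at the end, north-west


I read the runs as a ladder of times. On the first rung, at 0.625 d, Friday's triple product read 0% against a scatter of 1.5 percentage points, so I took it that something unseen stood before the products. The next rung was the reading time, 6.0 d. Above it, Friday's average pace gave one whole charge as triple product in 18.6 d and as side product in 47.1 d, both longer than the reading time, so I reckoned that these flasks would be read early.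

Then I went to logarithms. From Thursday to Friday, the logarithm of the product ratio rose 1.11 times as fast as that of the excess, c(reagent) minus c(starting material). I therefore took the ratio as first order in reagent. Friday's readings gave the selectivity factor K, triple product per side product for each molar of free reagent, as 14.4 /M, and the share is Kc/(1+Kc).

In north-east I expected c(reagent) to fall from 0.122 M towards 0.0280 M, and these two levels gave me shares of 28.7% and 63.7%. The logarithmic middle, 0.0584 M, gave me 45.7%. I put north-west between that and 63.7%, and left south unplaced.

The forecast said south 13%, north-east 30%, north-west 58%, best north-west, holding that “the first equivalent is taken up quickly”. For north-east I stood above it.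

The flasks gave south 46.2%, north-east 43.0%, north-west 55.3%, best north-west.

    starting material + reagent → mono adduct + by-product (k = 0.00465 /M/min)
    reagent + double product → triple product + by-product (k = 0.00536 /M/min)
    double product → side product (k = 2.79 × 10⁻⁴ /min)
    reagent + mono adduct → double product + by-product (k = 8.29 × 10⁻⁴ /M/min)

North-east's 5.75% of triple product and 7.61% of side product had a ratio which, divided by K, gave a level of 0.0525 M. Its reagent stood at 0.0203 M at 6.00 d, lower than the 0.0280 M I had taken as the low end. The neighbour of north-west charged with 0.030 M of reagent kept 16.0% of it at 6.00 d. The logarithmic middle of those two levels was 0.0120 M, and K turned that into a share of 14.7%. That neighbour gave 19.0%.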